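(The rate constants were set for the occasion.)

Dissolving is slow here, and a slow solid poses a question that one finished curve can hide: does it outlast the run, or does self-condensation use it up first? Solid substrate dissolves towards its solubility, and it also condenses with itself, two at a time. Dissolved substrate meets coupling partner, fed from the gas, to give target, and target meets dissolved substrate to give side product.

solid substrate 42 mM; gas 21 mM (held); time 5.0 h

- how much target there is at 5.0 h, in percent of the solid substrate charged
- the change that raises the amount of target at 5.0 h, in percent of the solid substrate charged most ("none" if none brings more than 2 percentage points) (green / amber / blue / grey / none)
- amount of target at 5.0 h, in percent of the solid substrate charged, after blue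

- green: doubling the solubility in step 1, all else as stated
- amber: doubling the dissolution coefficient of step 1, all else as stated
- blue: doubling the transfer coefficient of step 4, all else as stated
- grey: doubling the saturation concentration of gas, all else as stated

- in percentages every species weighs as the solid substrate in it: one side product or self-condensation product counts as two
- a doubled species enters its step squared and goes two at a time
- as a solid, counted per litre of solution: solid substrate
- at the start none of coupling partner is dissolved
- at the start none of the solid substrate is in solution
- run time (flask): 5.0 h

    solid substrate ⇌ dissolved substrate, rate k1*(cs1 - [dissolved substrate]) while solid is left; crystals form when [dissolved substrate] > cs1 (cs1 = 30 mM, k1 = 0.0064 min⁻¹)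
    dissolved substrate + coupling partner → target (k2 = 0.22 M⁻¹ min⁻¹)
    dissolved substrate + target → side product (k3 = 0.19 M⁻¹ min⁻¹)
    gas ⇌ coupling partner, rate k4*(csat - [coupling partner]) (k4 = 0.0024 min⁻¹, csat = 21 mM)
    2 solid substrate → self-condensation product (k5 = 0.063 M⁻¹ min⁻¹)

Here is my own reckoning. Dissolved substrate starts at 0.192 mM min⁻¹, bends at about 2.60 h and heads for 30 mM. Coupling partner starts at 0.0504 mM min⁻¹ and bends later, at about 6.94 h, heading for 21 mM. Target starts flat, since both its feeds start empty. On these undisturbed curves, coupling makes 8.08 mM by 5.0 h, or 19.2% of the charge. That is a ceiling, and I take the hand reckoning of the amount no further.

Now divide the rate of self-condensation by the rate of dissolving into an empty solution, and time drops out. This branching ratio is 1.16 at full charge and falls with the square of the solid. The dissolving share of the solid's loss therefore climbs from 46.3% at full charge, through 77.5% at half the charge, to 100% as the solid nears its end. This share is not linear in the solid, so I sum it over the charge by Simpson's rule, which gives an estimate of the reach, the solid that gets into solution before the solid is gone if the solution stays empty: 32.0 mM. The undisturbed curve carries a supply of 25.6 mM into solution by 5.0 h, which is less, so I expect solid to stand to the end.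

Doubling the solubility lifts the supply to 51.2 mM, above its reach of 35.9 mM, so I do not count on green's ceiling. Grey doubles the ceiling, while blue multiplies it by 1.61. I back grey of these three; amber I did not reckon.

The forecast says 9%, well under my ceiling, then 14.5% after blue, and grey, since “the saturation concentration roughly doubles the coupling partner throughout”.

The simulation gives 8.89%, 14.3% after blue, and grey, which gains 8.1 percentage points against 5.4 points for blue, 0.64 points for green and 0.61 points for amber.

In this flask 3.00% of the solid stands at 5.00 h, and 28.4 mM has entered solution, under the reach of 32.0 mM. Now take the neighbour charged with 10 mM. Its branching ratio starts at 0.0656, and its reach by the same sum, 9.79 mM, is less than the supply, so its solid should be gone before the end. At 5.00 h that neighbour holds 0% solid, and 9.77 mM has entered solution. Its target is 23.2% of its charge, which is 2.32 mM against 3.73 mM in this flask.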